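A direct plan would O-alkylate 3,5-dibromosalicylaldehyde A1 with racemic 2-chlorocyclohexanone A2 to ketone A3, aromatise the cyclohexanone ring with I2/DMSO to phenol A4, brominate para to the new hydroxyl to tribromide A5, methylate it to anisole A6 and exchange CHO for OH through formate A7. Its weakest steps would be:
- the etherification, because a phenoxide flanked by Br and CHO is a poor nucleophile towards a secondary, enolisable α-halo ketone;
- the dehydrogenative aromatisation, which must strip four hydrogens at 100 °C beside a free aldehyde and an HI-labile α-aryloxy ketone;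
- the four closing functional-group steps, which would add length without skeletal complexity and depend on para/ortho and anti-Smiles selectivity.

The route rests on building ring B itself instead of joining two benzene rings. Ring B (C1' ether carbon, C2' hydroxyl carbon, Br on C4' and C6') alternates Br, H, Br, H along C6'–C3', exactly the C3–C6 pattern of 3,5-dibromo-2-pyrone, while C1'–C2' is a two-carbon unit bearing two heteroatoms. A Diels–Alder/retro-Diels–Alder reaction of that pyrone with the aryloxyethynyl boronate of ring A would form C1'–C6' and C2'–C3', expel CO2 and deliver the fully substituted ring with boron marking the hydroxyl. The ether C–O bond is made at an sp carbon from 5-bromoguaiacol, so no hindered etherification, no dehydrogenation, no late bromination, methylation or formyl-to-hydroxyl exchange is needed.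

Key step: step 4

Step 1
Reactants: 1 5-bromo-2-methoxyphenol; 2 trichloroethylene
Product: 4 4-bromo-2-{[(E)-1,2-dichloroethenyl]oxy}-1-methoxybenzene, via dichloroacetylene 3 (not isolated)
Conditions: 2 (1.5 equiv), K2CO3 (2.0 equiv), DMF, 70 °C, closed vessel
Reagents that add atoms: none
Why: Elimination–addition vinylation of a phenol with trichloroethylene, in which carbonate dehydrochlorinates 2 to dichloroacetylene 3 and the phenoxide adds to it in anti fashion to give the (E)-1,2-dichlorovinyl ether, while the aryl bromide and the methyl ether are inert.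

Step 2
Reactants: 4 4-bromo-2-{[(E)-1,2-dichloroethenyl]oxy}-1-methoxybenzene
Product: 8 2-[(5-bromo-2-methoxyphenoxy)ethynyl]-4,4,5,5-tetramethyl-1,3,2-dioxaborolane, via chloroalkyne 5 (not isolated), via lithium acetylide 6 (not isolated), via lithium alkynylborate 7 (not isolated)
Conditions: n-BuLi (2.05 equiv), Et2O, −78 °C; iPrOBpin (1.1 equiv), −78 °C; HCl in Et2O (1.0 equiv), −78 °C → rt; filtered under N2, concentrated, used crude
Reagents that add atoms: 2-isopropoxy-4,4,5,5-tetramethyl-1,3,2-dioxaborolane (iPrOBpin), CC(C)OB1OC(C)(C)C(C)(C)O1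
Why: The dichlorovinyl ether route to lithium ynol-ether acetylides (deprotonation, β-elimination of LiCl to 5, chlorine–lithium exchange to 6) joined to the standard alkynylboronate preparation (ate complex 7 collapsed by HCl), in which the acid–base step and the exchange at the sp-bound chlorine should outpace bromine–lithium exchange at the electron-rich anisyl bromide in Et2O at −78 °C with just two equivalents of n-BuLi.

Step 3
Reactants: 9 coumalic acid (2-oxo-2H-pyran-5-carboxylic acid)
Product: 11 3,5-dibromo-2H-pyran-2-one, via 3-bromocoumalic acid 10 (not isolated)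
Conditions: NBS (2.5 equiv), LiOAc (20 mol %), MeCN/H2O, rt
Reagents that add atoms: N-bromosuccinimide (NBS), O=C1CCC(=O)N1Br
Why: Hunsdiecker-type bromodecarboxylation under catalytic-acetate conditions, in which the coumalate anion should be brominated electrophilically at C3 and then ipso at C5 with loss of CO2, the established way to this pyrone.

Step 4
Reactants: 8 2-[(5-bromo-2-methoxyphenoxy)ethynyl]-4,4,5,5-tetramethyl-1,3,2-dioxaborolane; 11 3,5-dibromo-2H-pyran-2-one
Product: 13 2-[3,5-dibromo-2-(5-bromo-2-methoxyphenoxy)phenyl]-4,4,5,5-tetramethyl-1,3,2-dioxaborolane, via bridged bicyclic lactone 12 (not isolated)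
Conditions: 8 (1.3 equiv), o-xylene, 130 °C, sealed tube, N2
Reagents that add atoms: none
Why: Thermal [4+2] cycloaddition across C3 and C6 of the electron-poor, ambiphilic pyrone 11 with the push–pull alkyne 8 is followed by retro-[4+2] loss of CO2 from the bridged lactone 12, which makes the sequence irreversible and delivers benzene ring B directly. The closest known reaction types are the cycloaddition–decarboxylation of 2-pyrones with alkynylboronates to aryl boronates and the regioselective cycloadditions of 3,5-dibromo-2-pyrone with enol ethers. Ring B is closed intermolecularly in a (4+2) mode that forms C1'–C6' and C2'–C3', and the two bridgehead stereocentres of 12 are erased on aromatisation, so no stereocontrol is needed. The selectivity required is regiochemical: in the asynchronous transition state the boron-bearing alkyne carbon (the nucleophilic β-carbon of the ynol ether, whose polarisation the empty boron orbital reinforces) should bond to the electrophilic C6 of the pyrone and the oxygen-bearing carbon to C3, which places the aryloxy group between Br and B, and the bulky Bpin also prefers the side of C6–H over that of C3–Br. With no transition metal present the three C–Br bonds and the C–B bond should stay intact, and an aryl ynol ether has no β-hydrogen for the retro-ene fragmentation that limits alkyl ynol ethers on heating.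

Step 5
Reactants: 13 2-[3,5-dibromo-2-(5-bromo-2-methoxyphenoxy)phenyl]-4,4,5,5-tetramethyl-1,3,2-dioxaborolane
Product: 15 3,5-dibromo-2-(5-bromo-2-methoxyphenoxy)phenol, via aryl pinacol borate 14 (not isolated)
Conditions: 30% aq. H2O2 (3 equiv), NaOH (1.5 equiv), THF/H2O, 0 °C → rt; then 1 M HCl
Reagents that add atoms: hydrogen peroxide, OO
Why: Alkaline peroxide oxidation of an aryl boronate, in which hydroperoxide adds to boron, the aryl group migrates from boron to oxygen at the same carbon and borate 14 is hydrolysed to the target phenol, while the aryl bromides and both ethers are inert and the phenoxide cannot start a Smiles shift onto the unactivated anisole ring.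

**Compound list**

1 | 5-bromo-2-methoxyphenol (5-bromoguaiacol) | COc1ccc(Br)cc1O | starting material
2 | trichloroethylene | ClC=C(Cl)Cl | starting material
3 | dichloroacetylene (not isolated) | ClC#CCl | intermediate
4 | 4-bromo-2-{[(E)-1,2-dichloroethenyl]oxy}-1-methoxybenzene | COc1ccc(Br)cc1O/C(Cl)=C\Cl | intermediate
5 | 4-bromo-2-[(chloroethynyl)oxy]-1-methoxybenzene (not isolated) | COc1ccc(Br)cc1OC#CCl | intermediate
6 | [(5-bromo-2-methoxyphenoxy)ethynyl]lithium (not isolated) | COc1ccc(Br)cc1OC#C[Li] | intermediate
7 | lithium [(5-bromo-2-methoxyphenoxy)ethynyl](isopropoxy)(pinacolato)borate (not isolated) | [Li+].COc1ccc(Br)cc1OC#C[B-]1(OC(C)C)OC(C)(C)C(C)(C)O1 | intermediate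
8 | 2-[(5-bromo-2-methoxyphenoxy)ethynyl]-4,4,5,5-tetramethyl-1,3,2-dioxaborolane | COc1ccc(Br)cc1OC#CB1OC(C)(C)C(C)(C)O1 | intermediate
9 | coumalic acid (2-oxo-2H-pyran-5-carboxylic acid) | OC(=O)C1=COC(=O)C=C1 | starting material
10 | 3-bromo-2-oxo-2H-pyran-5-carboxylic acid (3-bromocoumalic acid, not isolated) | OC(=O)C1=COC(=O)C(Br)=C1 | intermediate
11 | 3,5-dibromo-2H-pyran-2-one | O=C1OC=C(Br)C=C1Br | intermediate
12 | racemic 4,7-dibromo-5-(5-bromo-2-methoxyphenoxy)-6-(4,4,5,5-tetramethyl-1,3,2-dioxaborolan-2-yl)-2-oxabicyclo[2.2.2]octa-5,7-dien-3-one (not isolated) | O=C1OC2C(Br)=CC1(Br)C(Oc3cc(Br)ccc3OC)=C2B4OC(C)(C)C(C)(C)O4 | intermediate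
13 | 2-[3,5-dibromo-2-(5-bromo-2-methoxyphenoxy)phenyl]-4,4,5,5-tetramethyl-1,3,2-dioxaborolane | COc1ccc(Br)cc1Oc1c(B2OC(C)(C)C(C)(C)O2)cc(Br)cc1Br | intermediate
14 | 2-[3,5-dibromo-2-(5-bromo-2-methoxyphenoxy)phenoxy]-4,4,5,5-tetramethyl-1,3,2-dioxaborolane (not isolated) | COc1ccc(Br)cc1Oc1c(OB2OC(C)(C)C(C)(C)O2)cc(Br)cc1Br | intermediate
15 | 3,5-dibromo-2-(5-bromo-2-methoxyphenoxy)phenol | COc1ccc(Br)cc1Oc1c(O)cc(Br)cc1Br | target

**Step count and risks**

Total step count: 5. Longest linear sequence: 4 steps (steps 1, 2, 4 and 5); step 3 supplies the second partner of the key step.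

**Step 4.** The cycloaddition may be slower than thermal oligomerisation or adventitious protodeboronation of the push–pull alkyne, or the two partners may add in both orientations. The fallback would buy ring B ready-made and join it by nucleophilic aromatic substitution. It would set out from 1 and come back to the route at 15. Phenol 1 would displace fluoride from 1,5-dibromo-2-fluoro-3-nitrobenzene F1 (K2CO3, DMF, 60 °C) to give 1,5-dibromo-2-(5-bromo-2-methoxyphenoxy)-3-nitrobenzene F2. Reduction with Fe powder and NH4Cl in aqueous ethanol, which spares aryl bromides, should give 3,5-dibromo-2-(5-bromo-2-methoxyphenoxy)aniline F3. Diazotisation (NaNO2, aq. H2SO4, 0 °C) would give 3,5-dibromo-2-(5-bromo-2-methoxyphenoxy)benzenediazonium hydrogensulfate F4. Hydroxy-dediazoniation with Cu2O in aqueous Cu(NO3)2 at rt would then give 15; these conditions are chosen because capture of the aryl radical by divalent copper should outrun Pschorr-type closure to a dibenzofuran.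

**Step 2.** Bromine–lithium exchange at the ring A bromide may compete with the desired deprotonation and chlorine–lithium exchange, and the alkynyl boronate may hydrolyse on handling. The fallback would reach the acetylide with an amide base only, by the classical bromovinyl ether sequence. It would set out from 1 and come back to the route at 6. Williamson alkylation of 1 with excess 1,2-dibromoethane (K2CO3, MeCN, reflux) would give 4-bromo-2-(2-bromoethoxy)-1-methoxybenzene F5. Elimination with KOtBu in THF would give 4-bromo-2-(ethenyloxy)-1-methoxybenzene F6. Addition of Br2 in CH2Cl2 at −78 °C would give racemic 4-bromo-2-(1,2-dibromoethoxy)-1-methoxybenzene F7. Dehydrobromination with PhNEt2 at 100 °C would give 4-bromo-2-[(2-bromoethenyl)oxy]-1-methoxybenzene F8 as an E/Z mixture. LiN(iPr)2 (2.2 equiv, THF, −78 °C) should then eliminate HBr and deprotonate the alkyne to give 6, which would be borylated as in step 2.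

**Step 3.** Bromodecarboxylation at C5 may outrun bromination at C3, leaving a monobromopyrone that does not take up the second bromine, and the lactone may open in the aqueous medium. The fallback would install the C3 bromine separately on the ester, where no decarboxylation can compete. It would set out from 9 and come back to the route at 10. Fischer esterification (MeOH, H2SO4) would give methyl 2-oxo-2H-pyran-5-carboxylate F9. Bromine addition and elimination (Br2, CH2Cl2, then Et3N) would give methyl 3-bromo-2-oxo-2H-pyran-5-carboxylate F10. Acid hydrolysis (aq. HCl, AcOH, reflux) should give 10, which would be bromodecarboxylated with NBS and LiOAc to 11.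

**Further compounds**

F1 | step 4 | 1,5-dibromo-2-fluoro-3-nitrobenzene | [O-][N+](=O)c1cc(Br)cc(Br)c1F
F2 | step 4 | 1,5-dibromo-2-(5-bromo-2-methoxyphenoxy)-3-nitrobenzene | COc1ccc(Br)cc1Oc1c(cc(Br)cc1Br)[N+](=O)[O-]
F3 | step 4 | 3,5-dibromo-2-(5-bromo-2-methoxyphenoxy)aniline | COc1ccc(Br)cc1Oc1c(N)cc(Br)cc1Br
F4 | step 4 | 3,5-dibromo-2-(5-bromo-2-methoxyphenoxy)benzenediazonium hydrogensulfate | COc1ccc(Br)cc1Oc1c(cc(Br)cc1Br)[N+]#N.OS(=O)(=O)[O-]
F5 | step 2 | 4-bromo-2-(2-bromoethoxy)-1-methoxybenzene | COc1ccc(Br)cc1OCCBr
F6 | step 2 | 4-bromo-2-(ethenyloxy)-1-methoxybenzene | COc1ccc(Br)cc1OC=C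
F7 | step 2 | racemic 4-bromo-2-(1,2-dibromoethoxy)-1-methoxybenzene | COc1ccc(Br)cc1OC(Br)CBr
F8 | step 2 | 4-bromo-2-[(2-bromoethenyl)oxy]-1-methoxybenzene (E/Z mixture) | COc1ccc(Br)cc1OC=CBr
F9 | step 3 | methyl 2-oxo-2H-pyran-5-carboxylate (methyl coumalate) | COC(=O)C1=COC(=O)C=C1
F10 | step 3 | methyl 3-bromo-2-oxo-2H-pyran-5-carboxylate | COC(=O)C1=COC(=O)C(Br)=C1
A1 | direct plan | 3,5-dibromosalicylaldehyde | O=Cc1cc(Br)cc(Br)c1O
A2 | direct plan | racemic 2-chlorocyclohexanone | O=C1CCCCC1Cl
A3 | direct plan | racemic 3,5-dibromo-2-[(2-oxocyclohexyl)oxy]benzaldehyde | O=Cc1cc(Br)cc(Br)c1OC1CCCCC1=O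
A4 | direct plan | 3,5-dibromo-2-(2-hydroxyphenoxy)benzaldehyde | O=Cc1cc(Br)cc(Br)c1Oc1ccccc1O
A5 | direct plan | 3,5-dibromo-2-(5-bromo-2-hydroxyphenoxy)benzaldehyde | O=Cc1cc(Br)cc(Br)c1Oc1cc(Br)ccc1O
A6 | direct plan | 3,5-dibromo-2-(5-bromo-2-methoxyphenoxy)benzaldehyde | COc1ccc(Br)cc1Oc1c(C=O)cc(Br)cc1Br
A7 | direct plan | 3,5-dibromo-2-(5-bromo-2-methoxyphenoxy)phenyl formate | COc1ccc(Br)cc1Oc1c(OC=O)cc(Br)cc1Br
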